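**Plan**

- Retrosynthesis: the C-15 acetate goes back to a silyl ether. The C-3–C-4 bond of ring A is cut by a retro-Favorskii move that re-inserts the ester carbon C-18 between C-3 and C-4, giving the seven-membered α-chloro ketone 20. C-2–C-3 is then cut by a retro-Claisen ring expansion to the 2-methylene-5-vinyltetrahydrofuran 17 (vinyl lactone 16). C-1–C-10, C-4–C-19 and C-4–C-5 lead to cyclohexanone 10, and C-9–C-11 and C-8–CH3 to 2-methylcyclohexenone.
- Enabling feature: C-4 of ring A carries both CO2Me (C-18) and CH3 and sits next to the unsubstituted C-3 methylene. This is the signature of a Favorskii contraction of a 2-chloro-2-methylcycloalkanone whose ring is C-4, C-18, C-3, C-2, C-1, C-10, C-5. The Δ1(10) alkene lies γ,δ to C-18 in that ring, where a Claisen ring expansion places it.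
- Forward: ring B is the starting ring and receives C-8 and C-9. The side-chain alkene is made by carboalumination. An acetate arm at C-5 and a vinyl group at C-10 give a lactone, and methylenation plus Claisen shift build the seven-membered ring. Chlorination and Favorskii contraction close ring A, followed by desilylation and acetylation.
- Stereochemistry: C-8 comes from the chiral copper catalyst, C-9 from alkylation anti to the C-8 methyl, and 13E from syn-carboalumination. C-5 comes from kinetic alkylation on the face opposite both methyls, and C-4 is set in the Favorskii closure under control of C-5.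

Key step: step 12

Remark: atoms are numbered as in the halimane skeleton (ring A = C-1 to C-5 and C-10; ring B = C-5 to C-10; C-18 = ester carbon; C-19 = methyl on C-4; side chain C-11 to C-16). Compound numbers are plain numerals.
Remark: the configurations at C-10 (in 13 to 17) and at C-4 (in 16 to 20) are transient and do not reach the target. They are drawn as the expected major isomers, and 20 is carried as both C-4 epimers.

**Route**

Step 1
Reactants: 1 2-methylcyclohex-2-en-1-one
Product: 3 trimethyl{[(3R)-2,3-dimethylcyclohex-1-en-1-yl]oxy}silane, via aluminium enolate 2 (not isolated)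
Conditions: Me3Al, Cu(O2CC4H3S) (copper thiophene-2-carboxylate, 2 mol %), BINOL-derived phosphoramidite with a bis(1-phenylethyl)amino group (4 mol %), Et2O, −30 °C; then TMSOTf, THF, −30 → 0 °C
Reagents that add atoms: trimethylaluminium, C[Al](C)C; trimethylsilyl trifluoromethanesulfonate, C[Si](C)(C)OS(=O)(=O)C(F)(F)F
Why: Copper-catalysed asymmetric conjugate addition of a trialkylaluminium to a 2-substituted cyclohexenone should set C-8 (R) under ligand control (the ligand antipode is chosen accordingly), and O-silylation of the regiodefined aluminium enolate stores the C-9/C-10 enolate for step 3.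

Step 2
Reactants: 4 but-3-yn-1-ol
Product: 5 but-3-yn-1-yl trifluoromethanesulfonate
Conditions: Tf2O, pyridine, CH2Cl2, −78 → −20 °C (used at once)
Reagents that add atoms: trifluoromethanesulfonic anhydride, FC(F)(F)S(=O)(=O)OS(=O)(=O)C(F)(F)F
Why: Sulfonylation of a primary alcohol gives a homopropargylic triflate that should be reactive enough to alkylate a hindered enolate below the temperature at which elimination sets in.

Step 3
Reactants: 3 trimethyl{[(3R)-2,3-dimethylcyclohex-1-en-1-yl]oxy}silane; 5 but-3-yn-1-yl trifluoromethanesulfonate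
Product: 7 (2S,3R)-2-(but-3-yn-1-yl)-2,3-dimethylcyclohexan-1-one, via lithium enolate 6 (not isolated)
Conditions: MeLi, THF, 0 °C; then 5, −78 → −20 °C
Reagents that add atoms: methyllithium, [Li]C (lithium, in 6 only)
Why: Cleavage of the silyl enol ether gives the tetrasubstituted lithium enolate regiospecifically, and C-alkylation (enolate alkylation) should occur anti to the adjacent C-8 methyl, so the C-9 methyl ends cis to the C-8 methyl and the chain trans.

Step 4
Reactants: 7 (2S,3R)-2-(but-3-yn-1-yl)-2,3-dimethylcyclohexan-1-one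
Product: 9 (2S,3R)-2-[(3E)-5-hydroxy-3-methylpent-3-en-1-yl]-2,3-dimethylcyclohexan-1-one, via alkenylalane 8 (not isolated)
Conditions: Me3Al, Cp2ZrCl2 (20 mol %), H2O (1 equiv), CH2Cl2, −23 °C; then (CH2O)n, 0 → 25 °C
Reagents that add atoms: trimethylaluminium, C[Al](C)C; paraformaldehyde (as formaldehyde), C=O
Why: Negishi zirconium-catalysed carboalumination adds CH3 and Al syn across the terminal alkyne with Al on the terminal carbon, which fixes the 13E geometry; the alkenylalane is hydroxymethylated with retention, and the low-temperature water-accelerated variant should spare the hindered ketone.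

Step 5
Reactants: 9 (2S,3R)-2-[(3E)-5-hydroxy-3-methylpent-3-en-1-yl]-2,3-dimethylcyclohexan-1-one
Product: 10 (2S,3R)-2-{(3E)-5-[(tert-butyldiphenylsilyl)oxy]-3-methylpent-3-en-1-yl}-2,3-dimethylcyclohexan-1-one
Conditions: TBDPSCl, imidazole, DMF, 25 °C
Reagents that add atoms: tert-butyl(chloro)diphenylsilane, CC(C)(C)[Si](Cl)(c1ccccc1)c1ccccc1
Why: Silylation of the primary allylic alcohol gives an ether that should tolerate amide bases, organometallics, the titanium methylenating agent, 180 °C and methoxide.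

Step 6
Reactants: 10 (2S,3R)-2-{(3E)-5-[(tert-butyldiphenylsilyl)oxy]-3-methylpent-3-en-1-yl}-2,3-dimethylcyclohexan-1-one
Product: 12 methyl 2-[(1S,3S,4R)-3-{(3E)-5-[(tert-butyldiphenylsilyl)oxy]-3-methylpent-3-en-1-yl}-3,4-dimethyl-2-oxocyclohexyl]acetate, via lithium enolate 11 (not isolated)
Conditions: LiN(i-Pr)2, THF, −78 °C; BrCH2CO2Me, DMPU, −78 → −45 °C; AcOH quench at −78 °C
Reagents that add atoms: lithium diisopropylamide, CC(C)N([Li])C(C)C (lithium, in 11 only); methyl bromoacetate, COC(=O)CBr
Why: C-5 is the only enolisable position, and ketone enolate alkylation should occur on the ring face opposite the C-8 and C-9 methyl groups (in either half-chair one of them is axial on that face, while the other face is open when the C-9 methyl is axial), which sets C-5 kinetically; the cold acidic quench avoids epimerisation.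

Step 7
Reactants: 12 methyl 2-[(1S,3S,4R)-3-{(3E)-5-[(tert-butyldiphenylsilyl)oxy]-3-methylpent-3-en-1-yl}-3,4-dimethyl-2-oxocyclohexyl]acetate
Product: 14 (3aS,6R,7S,7aS)-7a-ethenyl-6,7-dimethyl-7-{(3E)-5-[(tert-butyldiphenylsilyl)oxy]-3-methylpent-3-en-1-yl}hexahydro-1-benzofuran-2(3H)-one, via tertiary alkoxide 13 (not isolated)
Conditions: CH2=CHMgBr, CeCl3, THF, −78 °C; then 25 °C
Reagents that add atoms: vinylmagnesium bromide, C=C[Mg]Br
Why: The organocerium reagent should add to the hindered ketone without enolising C-5 and faster than to the ester, from the axial direction anti to the axial C-9 methyl (the other chair is blocked by an axial C-8 methyl), and the equatorial alkoxide then closes the trans-fused γ-lactone on the neighbouring ester arm (5-exo-trig acyl substitution).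

Step 8
Reactants: 14 (3aS,6R,7S,7aS)-7a-ethenyl-6,7-dimethyl-7-{(3E)-5-[(tert-butyldiphenylsilyl)oxy]-3-methylpent-3-en-1-yl}hexahydro-1-benzofuran-2(3H)-one
Product: 16 (3S,3aS,6R,7S,7aS)-7a-ethenyl-3,6,7-trimethyl-7-{(3E)-5-[(tert-butyldiphenylsilyl)oxy]-3-methylpent-3-en-1-yl}hexahydro-1-benzofuran-2(3H)-one, via lithium enolate 15 (not isolated)
Conditions: LiN(i-Pr)2, THF, −78 °C; MeI, −78 → −30 °C
Reagents that add atoms: lithium diisopropylamide, CC(C)N([Li])C(C)C (lithium, in 15 only); iodomethane, CI
Why: Lactone enolate methylation installs C-19 before the ring expansion, so that the two α-carbons of the later ketone differ; methyl should enter anti to C-6, but the C-4 configuration is reset in step 12.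

Step 9
Reactants: 16 (3S,3aS,6R,7S,7aS)-7a-ethenyl-3,6,7-trimethyl-7-{(3E)-5-[(tert-butyldiphenylsilyl)oxy]-3-methylpent-3-en-1-yl}hexahydro-1-benzofuran-2(3H)-one
Product: 17 (3S,3aS,6R,7S,7aS)-7a-ethenyl-3,6,7-trimethyl-2-methylidene-7-{(3E)-5-[(tert-butyldiphenylsilyl)oxy]-3-methylpent-3-en-1-yl}octahydro-1-benzofuran
Conditions: Cp2TiMe2, toluene, pyridine (1 %), 70 °C, dark
Reagents that add atoms: dimethyltitanocene, C[Ti](C)(C1C=CC=C1)C1C=CC=C1
Why: Petasis methylenation converts the lactone carbonyl into the exocyclic enol ether through Cp2Ti=CH2 under non-acidic conditions, which should keep the new double bond exocyclic and leave the other alkenes and the silyl ether untouched.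

Step 10
Reactants: 17 (3S,3aS,6R,7S,7aS)-7a-ethenyl-3,6,7-trimethyl-2-methylidene-7-{(3E)-5-[(tert-butyldiphenylsilyl)oxy]-3-methylpent-3-en-1-yl}octahydro-1-benzofuran
Product: 18 (1S,2S,8S,9R)-2,8,9-trimethyl-8-{(3E)-5-[(tert-butyldiphenylsilyl)oxy]-3-methylpent-3-en-1-yl}bicyclo[5.4.0]undec-6-en-3-one
Conditions: xylenes, Et3N (trace), base-washed sealed tube, 180 °C
Reagents that add atoms: none
Why: Claisen ring expansion of a 2-methylene-5-vinyltetrahydrofuran to a cyclohept-4-enone: the [3,3] shift through a boat transition state forms C-2–C-3, breaks C-10–O and makes C-18 a ketone, and the new Δ1(10) alkene must be cis inside the seven-membered ring, so its position and geometry are fixed.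

Step 11
Reactants: 18 (1S,2S,8S,9R)-2,8,9-trimethyl-8-{(3E)-5-[(tert-butyldiphenylsilyl)oxy]-3-methylpent-3-en-1-yl}bicyclo[5.4.0]undec-6-en-3-one
Product: 20 (1R,8S,9R)-2-chloro-2,8,9-trimethyl-8-{(3E)-5-[(tert-butyldiphenylsilyl)oxy]-3-methylpent-3-en-1-yl}bicyclo[5.4.0]undec-6-en-3-one (both C-4 epimers), via silyl enol ether 19 (not isolated)
Conditions: i-Pr2NMgBr, TMSCl, Et3N, HMPA, Et2O, 25 °C; then NCS, THF, 0 °C
Reagents that add atoms: chlorotrimethylsilane, C[Si](C)(C)Cl (silicon, in 19 only); N-chlorosuccinimide, O=C1CCC(=O)N1Cl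
Why: Equilibrating enolisation with the bromomagnesium amide gives the more substituted (C-4) silyl enol ether, and electrophilic chlorination of it by NCS should give the tertiary α-chloro ketone without touching the isolated alkenes; any C-3 chloride from the minor enol ether would enter the same cyclopropanone manifold in step 12.

Step 12
Reactants: 20 (1R,8S,9R)-2-chloro-2,8,9-trimethyl-8-{(3E)-5-[(tert-butyldiphenylsilyl)oxy]-3-methylpent-3-en-1-yl}bicyclo[5.4.0]undec-6-en-3-one
Product: 22 methyl (1S,5S,6R,8aR)-5-{(3E)-5-[(tert-butyldiphenylsilyl)oxy]-3-methylpent-3-en-1-yl}-1,5,6-trimethyl-1,2,3,5,6,7,8,8a-octahydronaphthalene-1-carboxylate, via cyclopropanone 21 (not isolated)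
Conditions: NaOMe (3 equiv), MeOH, 0 → 25 °C
Reagents that add atoms: sodium methoxide, C[O-].[Na+]
Why: Methoxide removes H-3 (the only enolisable position), the enolate expels chloride and the C-3–C-4 bond forms across the carbonyl, so the seven-membered ring becomes cyclopropanone 21, which already contains six-membered ring A; methoxide then adds to C-18 and the hemiketal anion opens toward the less substituted carbanion at C-3, which is protonated, leaving CO2Me on C-4. The closest known reaction is the Favorskii ring contraction of 2-chloro-2-methylcyclohexanone to methyl 1-methylcyclopentanecarboxylate. Ring A is closed in a 3-exo-tet displacement (in the ionised limit a disrotatory two-electron closure of the oxyallyl species), that is a transannular 1,3-bond across C-18 of the seven-membered ring. The new stereocentre C-4 is controlled by C-5: in methanol the tertiary chloride ionises from the enolate, so both chloride epimers should converge on one planar oxyallyl species, and closure on the face anti to H-5 keeps the C-19 methyl eclipsed with H-5 and not with C-6, which puts C-18 (CO2Me) trans to H-5 as in the target. The step needs regioselective cleavage of C-18–C-3 over C-18–C-4, secured by the secondary versus tertiary carbanion, and Favorskii closure in preference to solvolysis or dehydrochlorination, favoured by excess methoxide and by the absence of any other acidic site.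

Step 13
Reactants: 22 methyl (1S,5S,6R,8aR)-5-{(3E)-5-[(tert-butyldiphenylsilyl)oxy]-3-methylpent-3-en-1-yl}-1,5,6-trimethyl-1,2,3,5,6,7,8,8a-octahydronaphthalene-1-carboxylate
Product: 23 methyl (1S,5S,6R,8aR)-5-[(3E)-5-hydroxy-3-methylpent-3-en-1-yl]-1,5,6-trimethyl-1,2,3,5,6,7,8,8a-octahydronaphthalene-1-carboxylate
Conditions: Bu4NF, THF, 25 °C
Reagents that add atoms: none
Why: Fluoride-induced desilylation frees the primary allylic alcohol, and the hindered tertiary methyl ester should not be affected.

Step 14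
Reactants: 23 methyl (1S,5S,6R,8aR)-5-[(3E)-5-hydroxy-3-methylpent-3-en-1-yl]-1,5,6-trimethyl-1,2,3,5,6,7,8,8a-octahydronaphthalene-1-carboxylate
Product: 24 methyl (1S,5S,6R,8aR)-5-[(3E)-5-(acetyloxy)-3-methylpent-3-en-1-yl]-1,5,6-trimethyl-1,2,3,5,6,7,8,8a-octahydronaphthalene-1-carboxylate
Conditions: Ac2O, pyridine, DMAP (cat.), CH2Cl2, 25 °C
Reagents that add atoms: acetic anhydride, CC(=O)OC(C)=O
Why: Nucleophile-catalysed acylation of the primary allylic alcohol under basic conditions should give the acetate without allylic transposition.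

**Compound list**

1 | 2-methylcyclohex-2-en-1-one | CC1=CCCCC1=O | starting material
2 | dimethylaluminium (3R)-2,3-dimethylcyclohex-1-en-1-olate | C[C@@H]1CCCC(O[Al](C)C)=C1C | intermediate
3 | trimethyl{[(3R)-2,3-dimethylcyclohex-1-en-1-yl]oxy}silane | C[C@@H]1CCCC(O[Si](C)(C)C)=C1C | intermediate
4 | but-3-yn-1-ol | C#CCCO | starting material
5 | but-3-yn-1-yl trifluoromethanesulfonate | C#CCCOS(=O)(=O)C(F)(F)F | intermediate
6 | lithium (3R)-2,3-dimethylcyclohex-1-en-1-olate | C[C@@H]1CCCC([O-])=C1C.[Li+] | intermediate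
7 | (2S,3R)-2-(but-3-yn-1-yl)-2,3-dimethylcyclohexan-1-one | O=C1CCC[C@@H](C)[C@]1(C)CCC#C | intermediate
8 | (E)-alkenyldimethylalane from 7 (AlMe2 on C-14, cis to the new C-13 methyl) | O=C1CCC[C@@H](C)[C@]1(C)CC/C(C)=C/[Al](C)C | intermediate
9 | (2S,3R)-2-[(3E)-5-hydroxy-3-methylpent-3-en-1-yl]-2,3-dimethylcyclohexan-1-one | O=C1CCC[C@@H](C)[C@]1(C)CC/C(C)=C/CO | intermediate
10 | (2S,3R)-2-{(3E)-5-[(tert-butyldiphenylsilyl)oxy]-3-methylpent-3-en-1-yl}-2,3-dimethylcyclohexan-1-one | O=C1CCC[C@@H](C)[C@]1(C)CC/C(C)=C/CO[Si](c2ccccc2)(c3ccccc3)C(C)(C)C | intermediate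
11 | lithium enolate of 10 (C-5=C-10) | [Li+].[O-]C1=CCC[C@@H](C)[C@]1(C)CC/C(C)=C/CO[Si](c2ccccc2)(c3ccccc3)C(C)(C)C | intermediate
12 | methyl 2-[(1S,3S,4R)-3-{(3E)-5-[(tert-butyldiphenylsilyl)oxy]-3-methylpent-3-en-1-yl}-3,4-dimethyl-2-oxocyclohexyl]acetate | COC(=O)C[C@@H]1CC[C@@H](C)[C@](C)(CC/C(C)=C/CO[Si](c2ccccc2)(c3ccccc3)C(C)(C)C)C1=O | intermediate
13 | metal alkoxide of methyl 2-[(1S,2S,3S,4R)-2-ethenyl-2-hydroxy-3-{(3E)-5-[(tert-butyldiphenylsilyl)oxy]-3-methylpent-3-en-1-yl}-3,4-dimethylcyclohexyl]acetate (drawn as the alcohol) | COC(=O)C[C@@H]1CC[C@@H](C)[C@](C)(CC/C(C)=C/CO[Si](c2ccccc2)(c3ccccc3)C(C)(C)C)[C@]1(O)C=C | intermediate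
14 | (3aS,6R,7S,7aS)-7a-ethenyl-6,7-dimethyl-7-{(3E)-5-[(tert-butyldiphenylsilyl)oxy]-3-methylpent-3-en-1-yl}hexahydro-1-benzofuran-2(3H)-one (trans-fused; vinyl trans to both methyls) | O=C1C[C@@H]2CC[C@@H](C)[C@](C)(CC/C(C)=C/CO[Si](c3ccccc3)(c4ccccc4)C(C)(C)C)[C@@]2(C=C)O1 | intermediate
15 | lithium enolate of 14 (C-4=C-18) | [Li+].[O-]C1=C[C@@H]2CC[C@@H](C)[C@](C)(CC/C(C)=C/CO[Si](c3ccccc3)(c4ccccc4)C(C)(C)C)[C@@]2(C=C)O1 | intermediate
16 | (3S,3aS,6R,7S,7aS)-7a-ethenyl-3,6,7-trimethyl-7-{(3E)-5-[(tert-butyldiphenylsilyl)oxy]-3-methylpent-3-en-1-yl}hexahydro-1-benzofuran-2(3H)-one | O=C1[C@@H](C)[C@@H]2CC[C@@H](C)[C@](C)(CC/C(C)=C/CO[Si](c3ccccc3)(c4ccccc4)C(C)(C)C)[C@@]2(C=C)O1 | intermediate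
17 | (3S,3aS,6R,7S,7aS)-7a-ethenyl-3,6,7-trimethyl-2-methylidene-7-{(3E)-5-[(tert-butyldiphenylsilyl)oxy]-3-methylpent-3-en-1-yl}octahydro-1-benzofuran | C=C1[C@@H](C)[C@@H]2CC[C@@H](C)[C@](C)(CC/C(C)=C/CO[Si](c3ccccc3)(c4ccccc4)C(C)(C)C)[C@@]2(C=C)O1 | intermediate
18 | (1S,2S,8S,9R)-2,8,9-trimethyl-8-{(3E)-5-[(tert-butyldiphenylsilyl)oxy]-3-methylpent-3-en-1-yl}bicyclo[5.4.0]undec-6-en-3-one | C[C@@H]1C(=O)CCC=C2[C@H]1CC[C@@H](C)[C@]2(C)CC/C(C)=C/CO[Si](c3ccccc3)(c4ccccc4)C(C)(C)C | intermediate
19 | trimethylsilyl enol ether of 18 toward C-4 (C-4=C-18) | CC1=C(O[Si](C)(C)C)CCC=C2[C@H]1CC[C@@H](C)[C@]2(C)CC/C(C)=C/CO[Si](c3ccccc3)(c4ccccc4)C(C)(C)C | intermediate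
20 | (1R,8S,9R)-2-chloro-2,8,9-trimethyl-8-{(3E)-5-[(tert-butyldiphenylsilyl)oxy]-3-methylpent-3-en-1-yl}bicyclo[5.4.0]undec-6-en-3-one, both C-4 epimers | CC1(Cl)C(=O)CCC=C2[C@H]1CC[C@@H](C)[C@]2(C)CC/C(C)=C/CO[Si](c3ccccc3)(c4ccccc4)C(C)(C)C | intermediate
21 | cyclopropanone spanning C-3 and C-4 of ring A, C-18 bridge on the face opposite H-5 | C[C@]12C(=O)[C@H]1CC=C1[C@H]2CC[C@@H](C)[C@]1(C)CC/C(C)=C/CO[Si](c3ccccc3)(c4ccccc4)C(C)(C)C | intermediate
22 | methyl (1S,5S,6R,8aR)-5-{(3E)-5-[(tert-butyldiphenylsilyl)oxy]-3-methylpent-3-en-1-yl}-1,5,6-trimethyl-1,2,3,5,6,7,8,8a-octahydronaphthalene-1-carboxylate | COC(=O)[C@@]1(C)CCC=C2[C@H]1CC[C@@H](C)[C@]2(C)CC/C(C)=C/CO[Si](c3ccccc3)(c4ccccc4)C(C)(C)C | intermediate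
23 | methyl (1S,5S,6R,8aR)-5-[(3E)-5-hydroxy-3-methylpent-3-en-1-yl]-1,5,6-trimethyl-1,2,3,5,6,7,8,8a-octahydronaphthalene-1-carboxylate | COC(=O)[C@@]1(C)CCC=C2[C@H]1CC[C@@H](C)[C@]2(C)CC/C(C)=C/CO | intermediate
24 | methyl (1S,5S,6R,8aR)-5-[(3E)-5-(acetyloxy)-3-methylpent-3-en-1-yl]-1,5,6-trimethyl-1,2,3,5,6,7,8,8a-octahydronaphthalene-1-carboxylate | COC(=O)[C@@]1(C)CCC=C2[C@H]1CC[C@@H](C)[C@]2(C)CC/C(C)=C/COC(C)=O | target

**Step count and risks**

Total step count: 14. Longest linear sequence: 13 (steps 1 and 3 to 14).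

Steps most likely to fail:

1. Step 12 (Favorskii contraction). The oxyallyl intermediate may be captured by methanol or lose HCl before it closes, or the ring may close on the wrong face of C-4. The fallback builds ring A by cycloaddition instead of ring contraction. It sets out from ketone 10: kinetic enolisation (LiN(i-Pr)2, then PhNTf2) gives the C-10 enol triflate F1. Stille coupling with tributyl(vinyl)stannane (Pd(PPh3)4, a zerovalent palladium complex, with LiCl) gives the 1-vinylcyclohexene diene F2. A Diels–Alder reaction of F2 with methyl methacrylate (EtAlCl2, CH2Cl2, −40 °C) then forms C-2–C-3 and C-4–C-5 and comes back to the route at 22. The ring-bound diene terminus should direct the ester-bearing carbon to C-5. The ester-endo transition state places CO2Me trans to H-5, and approach opposite the axial C-9 methyl should set C-5.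

2. Step 10 (Claisen ring expansion). The exocyclic enol ether double bond may migrate into the ring under trace acid, which would lead to a five-membered carbocycle, or the substrate may decompose at the temperature the boat transition state needs. The fallback replaces the thermal shift by ionisation and recombination. It sets out from lactone 16: Wittig olefination of the lactone carbonyl with Ph3P=CHCO2Et (toluene, 110 °C) gives the ethyl (tetrahydrofuran-2-ylidene)acetate F3. Pd(PPh3)4 with dppe in DMSO (zerovalent palladium) ionises the tertiary allylic C-10–O bond of F3 to a π-allyl and β-keto ester enolate pair. This pair should recombine at the terminal allyl carbon C-2, because C-10 is fully substituted, to give the cycloheptenone β-keto ester F4. Krapcho dealkoxycarbonylation (LiCl, wet DMSO, 150 °C) then comes back to the route at 18.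

3. Step 6 (alkylation at C-5). Facial selectivity may be poor, or the product may epimerise by proton transfer, since the two C-5 epimers are expected to be of similar stability. The fallback uses auxiliary control. It sets out from ketone 10: condensation with (S)-1-amino-2-(methoxymethyl)pyrrolidine gives the hydrazone F5. Deprotonation with LiN(i-Pr)2 and alkylation with methyl bromoacetate (Enders hydrazone alkylation) gives the alkylated hydrazone F6, with the face fixed by the chelated azaenolate. Hydrolysis with aqueous oxalic acid then comes back to the route at 12 without epimerisation.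

**Further compounds**

F1 | step 12 | (5R,6S)-6-{(3E)-5-[(tert-butyldiphenylsilyl)oxy]-3-methylpent-3-en-1-yl}-5,6-dimethylcyclohex-1-en-1-yl trifluoromethanesulfonate | FC(F)(F)S(=O)(=O)OC1=CCC[C@@H](C)[C@]1(C)CC/C(C)=C/CO[Si](c2ccccc2)(c3ccccc3)C(C)(C)C
F2 | step 12 | 1-ethenylcyclohexene diene from F1 (vinyl on C-10, C-5=C-10) | C=CC1=CCC[C@@H](C)[C@]1(C)CC/C(C)=C/CO[Si](c2ccccc2)(c3ccccc3)C(C)(C)C
F3 | step 10 | ethyl 2-(tetrahydrofuran-2-ylidene)acetate derived from 16 (enol ether geometry not defined) | CCOC(=O)C=C1[C@@H](C)[C@@H]2CC[C@@H](C)[C@](C)(CC/C(C)=C/CO[Si](c3ccccc3)(c4ccccc4)C(C)(C)C)[C@@]2(C=C)O1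
F4 | step 10 | ethyl ester of the 3-carboxy derivative of 18 (β-keto ester, C-3 epimers) | C[C@@H]1C(=O)C(C(=O)OCC)CC=C2[C@H]1CC[C@@H](C)[C@]2(C)CC/C(C)=C/CO[Si](c3ccccc3)(c4ccccc4)C(C)(C)C
F5 | step 6 | (S)-1-amino-2-(methoxymethyl)pyrrolidine hydrazone of 10 | COC[C@@H]1CCCN1N=C1CCC[C@@H](C)[C@]1(C)CC/C(C)=C/CO[Si](c2ccccc2)(c3ccccc3)C(C)(C)C
F6 | step 6 | (S)-1-amino-2-(methoxymethyl)pyrrolidine hydrazone of 12 | COC[C@@H]1CCCN1N=C1[C@H](CC(=O)OC)CC[C@@H](C)[C@]1(C)CC/C(C)=C/CO[Si](c2ccccc2)(c3ccccc3)C(C)(C)C
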